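**Retrosynthetic overview**

1. The target is the (3R)-isoflavan: ring A is the benzo ring of the chroman, ring C its dihydropyran, ring B the aryl group on C3, ring D the 2,2-dimethylpyran fused to ring B.
2. Late disconnections: the two O-allyl groups (O-7, O-4'), ring D (prenal annulation at the free 2'-OH and C3'), and the aromaticity of ring B, which is carried as a 3-allyloxycyclohex-2-enone.
3. Key disconnection: C3–C4 of ring C, closed by an asymmetric intramolecular Stetter reaction of a salicylaldehyde ether (C4 = CHO) onto the exocyclic enone C3=C1'–C2'=O.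
4. Enabling feature: ring B is a resorcinol with O-2' ortho to C1'. Written as its dihydro enol ether, C2' is a ketone conjugated to C1'=C3, so C3 becomes an acceptor carbon. C3 is then not an α-aryl ketone centre while C4=O is present, and O-2' (ketone, later free phenol) is differentiated from O-4' (enol ether, later allyl ether).
5. Fragments: enone alcohol 7 from cyclohexane-1,3-dione, aldehyde 11 from 5-bromo-2,4-dihydroxybenzaldehyde, joined by a Mitsunobu reaction. Ring order: A (bought), C (step 8), B aromatised (step 11), D (step 12).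

Key step: step 8

Remark: the SMILES is read as (R) at C3 of the chroman (isoflavan numbering, ring B primed); the sense of induction of the triazolium catalyst in step 8 is fixed in a test run, both antipodes being accessible, and the one that gives (3R)-13 is used.

**Route**

Step 1
Reactants: 1 cyclohexane-1,3-dione
Product: 2 3-(prop-2-en-1-yloxy)cyclohex-2-en-1-one
Conditions: allyl alcohol (3 equiv), p-toluenesulfonic acid monohydrate (5 mol %), toluene, reflux, Dean–Stark
Reagents that add atoms: allyl alcohol, C=CCO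
Why: Acid-catalysed enol etherification of a cyclic 1,3-dione (vinylogous Fischer esterification) is driven by azeotropic removal of water and installs the allyl group that later protects O-4'.

Step 2
Reactants: 2 3-(prop-2-en-1-yloxy)cyclohex-2-en-1-one; 3 2-[(tert-butyldimethylsilyl)oxy]acetaldehyde
Product: 4 6-{2-[(tert-butyldimethylsilyl)oxy]-1-hydroxyethyl}-3-(prop-2-en-1-yloxy)cyclohex-2-en-1-one (diastereomer mixture)
Conditions: LiN(i-Pr)2 (1.1 equiv), THF, −78 °C; then 3, −78 °C; aq NH4Cl
Reagents that add atoms: none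
Why: Stork–Danheiser kinetic deprotonation of the vinylogous ester at C6 followed by aldol addition to an unhindered aldehyde should give the β-hydroxy ketone, whose stereocenters are removed in step 3.

Step 3
Reactants: 4 aldol adduct
Product: 6 (6E)-6-{2-[(tert-butyldimethylsilyl)oxy]ethylidene}-3-(prop-2-en-1-yloxy)cyclohex-2-en-1-one, via mesylate 5 (not isolated)
Conditions: MsCl, Et3N, CH2Cl2, 0 °C; then DBU, 0 °C → rt
Reagents that add atoms: none
Why: Mesylation and E1cB elimination complete the aldol condensation and should give the conjugated exocyclic enone as the thermodynamically preferred E isomer (CH2O group anti to the carbonyl).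

Step 4
Reactants: 6 (E)-enone silyl ether
Product: 7 (6E)-6-(2-hydroxyethylidene)-3-(prop-2-en-1-yloxy)cyclohex-2-en-1-one
Conditions: HF·pyridine, pyridine, THF, 0 °C → rt
Reagents that add atoms: none
Why: Fluoride-mediated desilylation under buffered conditions frees the primary allylic alcohol without hydrolysing the enol ether.

Step 5
Reactants: 8 5-bromo-2,4-dihydroxybenzaldehyde; 9 tributyl(3-methylbut-2-en-1-yl)stannane
Product: 10 2,4-dihydroxy-5-(3-methylbut-2-en-1-yl)benzaldehyde
Conditions: Pd(PPh3)4 (5 mol %), DMF, 90 °C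
Reagents that add atoms: none
Why: Stille coupling of the aryl bromide with the allylic stannane should place the prenyl group, bonded through its unsubstituted terminus, at the carbon that becomes C6, which removes any C6/C8 regiochemical question later.

Step 6
Reactants: 10 2,4-dihydroxy-5-(3-methylbut-2-en-1-yl)benzaldehyde
Product: 11 2-hydroxy-5-(3-methylbut-2-en-1-yl)-4-(prop-2-en-1-yloxy)benzaldehyde
Conditions: allyl bromide (1.05 equiv), K2CO3 (1.05 equiv), acetone, 40 °C
Reagents that add atoms: allyl bromide, C=CCBr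
Why: Williamson etherification should be selective for the 4-OH, which is the more acidic and more nucleophilic phenol because the 2-OH is held in a hydrogen bond to the aldehyde.

Step 7
Reactants: 7 (E)-allylic alcohol; 11 2-hydroxy-5-(3-methylbut-2-en-1-yl)-4-(prop-2-en-1-yloxy)benzaldehyde
Product: 12 5-(3-methylbut-2-en-1-yl)-2-{(2E)-2-[2-oxo-4-(prop-2-en-1-yloxy)cyclohex-3-en-1-ylidene]ethoxy}-4-(prop-2-en-1-yloxy)benzaldehyde
Conditions: PPh3, diisopropyl azodicarboxylate, THF, 0 °C → rt
Reagents that add atoms: none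
Why: Mitsunobu etherification of the acidic salicylaldehyde phenol with a primary allylic alcohol forms the O1–C2 bond by SN2 displacement and leaves the enone geometry unchanged.

Step 8
Reactants: 12 aldehyde-tethered alkylidene enone
Product: 13 (3R)-6-(3-methylbut-2-en-1-yl)-3-[2-oxo-4-(prop-2-en-1-yloxy)cyclohex-3-en-1-yl]-7-(prop-2-en-1-yloxy)-2,3-dihydro-4H-chromen-4-one (epimers at the cyclohexenone C1)
Conditions: 2-(pentafluorophenyl)-5a,10b-dihydro-4H,6H-indeno[2,1-b][1,2,4]triazolo[4,3-d][1,4]oxazin-2-ium tetrafluoroborate, C18H11BF9N3O, antipode per the remark (20 mol %), KN(SiMe3)2 (20 mol %), toluene, 23 °C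
Reagents that add atoms: none
Why: The free triazolylidene adds to the C4 aldehyde and proton transfer gives the Breslow intermediate, an acyl-anion equivalent at C4, which adds to C3, the β-carbon of the exocyclic enone conjugated to the C2' carbonyl; protonation of the enolate at C1' and loss of the carbene give the 1,4-diketone. The closest known reaction is the catalytic asymmetric intramolecular Stetter reaction of salicylaldehyde-derived ethers that carry α,β-disubstituted acceptors, which gives 3-substituted chroman-4-ones. Ring C is closed in the 6-exo-trig mode through the C3–C4 bond. The C3 stereocenter is set in the C–C bond-forming step by the chiral carbene, whose aminoindanol backbone shields one face of the Breslow enaminol so that the s-cis-locked (E)-acceptor is attacked from one face; C1' forms as an epimer mixture that is erased on aromatisation. The step needs conjugate addition at C3 to outrun benzoin-type self-condensation and base-induced isomerisation of the alkylidene enone, which is secured by the six-membered transition state, the absence of acidic O–H groups (both ring A oxygens are alkylated) and the use of only catalytic base. The new C3–H is α to an aryl ketone but carries an alkyl and not an aryl group, so it should be configurationally stable under these weakly basic conditions.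

Step 9
Reactants: 13 (3R)-chroman-4-one
Product: 14 (3R)-6-(3-methylbut-2-en-1-yl)-3-[2-oxo-4-(prop-2-en-1-yloxy)cyclohex-3-en-1-yl]-7-(prop-2-en-1-yloxy)-3,4-dihydro-2H-chromen-4-ol (mixture at C4 and at the cyclohexenone C1)
Conditions: NaBH4, MeOH/CH2Cl2, −20 → 0 °C
Reagents that add atoms: none
Why: Borohydride reduction should take the aryl ketone and leave the ester-like vinylogous ester carbonyl, and it removes the C4 carbonyl before C3 can epimerise; the C4 configuration is inconsequential.

Step 10
Reactants: 14 (3R)-chroman-4-ol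
Product: 15 6-[(3R)-6-(3-methylbut-2-en-1-yl)-7-(prop-2-en-1-yloxy)-3,4-dihydro-2H-chromen-3-yl]-3-(prop-2-en-1-yloxy)cyclohex-2-en-1-one (epimers at the cyclohexenone C6)
Conditions: Et3SiH (5 equiv), CF3CO2H (3 equiv), CH2Cl2, −40 °C
Reagents that add atoms: none
Why: Ionic hydrogenation: the C4 hydroxyl ionises to a cation stabilised by O-1 (ortho) and O-7 (para), and this cation is reduced by the silane; a protonated or O-alkylated vinylogous ester is not reduced, and C3 is not touched.

Step 11
Reactants: 15 (3R)-chromanyl cyclohexenone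
Product: 19 2-[(3R)-6-(3-methylbut-2-en-1-yl)-7-(prop-2-en-1-yloxy)-3,4-dihydro-2H-chromen-3-yl]-5-(prop-2-en-1-yloxy)phenol, via selenide 16 (not isolated), via selenoxide 17 (not isolated), via cyclohexadienone 18 (not isolated)
Conditions: LiN(i-Pr)2, THF, −78 °C; PhSeBr, −78 °C; crude selenide: mCPBA (1.0 equiv), CH2Cl2, −78 °C; pyridine, −78 °C → rt
Reagents that add atoms: none
Why: Selenation of the kinetic enolate at C1' and selenoxide syn-elimination toward the ring CH2 (C6'), preferred over the hindered C3 methine whose loss would give a tetrasubstituted exocyclic olefin, give a cross-conjugated dienone that tautomerises to the phenol, with O-2' free and O-4' allylated.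

Step 12
Reactants: 19 (3R)-phenol; 20 3-methylbut-2-enal
Product: 23 (3R)-3-[2,2-dimethyl-5-(prop-2-en-1-yloxy)-2H-chromen-8-yl]-6-(3-methylbut-2-en-1-yl)-7-(prop-2-en-1-yloxy)-3,4-dihydro-2H-chromene, via benzodioxaborinine 21 (not isolated), via ortho-quinone methide 22 (not isolated)
Conditions: PhB(OH)2 (1.0 equiv), AcOH (cat.), toluene, reflux, Dean–Stark
Reagents that add atoms: none
Why: Phenylboronic acid-templated ortho-hydroxyalkylation, thermal fragmentation to the ortho-quinone methide and oxa-6π electrocyclisation should build ring D at C3', the only free ortho position of the only free phenol.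

Step 13
Reactants: 23 bis(allyl ether)
Product: 24 (3R)-3-(5-hydroxy-2,2-dimethyl-2H-chromen-8-yl)-6-(3-methylbut-2-en-1-yl)-3,4-dihydro-2H-chromen-7-ol
Conditions: Pd(PPh3)4 (5 mol %), morpholine (10 equiv), THF, rt
Reagents that add atoms: none
Why: Tsuji–Trost deallylation: zerovalent palladium ionises both aryl allyl ethers to π-allyl complexes that morpholine traps, while the prenyl group, the chromene and C3 are not affected.

**Compound list**

1 | cyclohexane-1,3-dione | O=C1CCCC(=O)C1 | starting material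
2 | 3-(prop-2-en-1-yloxy)cyclohex-2-en-1-one | O=C1C=C(OCC=C)CCC1 | intermediate
3 | 2-[(tert-butyldimethylsilyl)oxy]acetaldehyde | O=CCO[Si](C)(C)C(C)(C)C | starting material
4 | 6-{2-[(tert-butyldimethylsilyl)oxy]-1-hydroxyethyl}-3-(prop-2-en-1-yloxy)cyclohex-2-en-1-one (diastereomer mixture) | O=C1C=C(OCC=C)CCC1C(O)CO[Si](C)(C)C(C)(C)C | intermediate
5 | methanesulfonate of 4 (not isolated) | O=C1C=C(OCC=C)CCC1C(OS(C)(=O)=O)CO[Si](C)(C)C(C)(C)C | intermediate
6 | (6E)-6-{2-[(tert-butyldimethylsilyl)oxy]ethylidene}-3-(prop-2-en-1-yloxy)cyclohex-2-en-1-one | O=C1C=C(OCC=C)CC/C1=C\CO[Si](C)(C)C(C)(C)C | intermediate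
7 | (6E)-6-(2-hydroxyethylidene)-3-(prop-2-en-1-yloxy)cyclohex-2-en-1-one | O=C1C=C(OCC=C)CC/C1=C\CO | intermediate
8 | 5-bromo-2,4-dihydroxybenzaldehyde | O=Cc1cc(Br)c(O)cc1O | starting material
9 | tributyl(3-methylbut-2-en-1-yl)stannane | CC(C)=CC[Sn](CCCC)(CCCC)CCCC | starting material
10 | 2,4-dihydroxy-5-(3-methylbut-2-en-1-yl)benzaldehyde | CC(C)=CCc1cc(C=O)c(O)cc1O | intermediate
11 | 2-hydroxy-5-(3-methylbut-2-en-1-yl)-4-(prop-2-en-1-yloxy)benzaldehyde | CC(C)=CCc1cc(C=O)c(O)cc1OCC=C | intermediate
12 | 5-(3-methylbut-2-en-1-yl)-2-{(2E)-2-[2-oxo-4-(prop-2-en-1-yloxy)cyclohex-3-en-1-ylidene]ethoxy}-4-(prop-2-en-1-yloxy)benzaldehyde | CC(C)=CCc1cc(C=O)c(cc1OCC=C)OC/C=C1\CCC(OCC=C)=CC1=O | intermediate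
13 | (3R)-6-(3-methylbut-2-en-1-yl)-3-[2-oxo-4-(prop-2-en-1-yloxy)cyclohex-3-en-1-yl]-7-(prop-2-en-1-yloxy)-2,3-dihydro-4H-chromen-4-one (epimers at cyclohexenone C1) | CC(C)=CCc1cc2c(cc1OCC=C)OC[C@@H](C1CCC(OCC=C)=CC1=O)C2=O | intermediate
14 | (3R)-6-(3-methylbut-2-en-1-yl)-3-[2-oxo-4-(prop-2-en-1-yloxy)cyclohex-3-en-1-yl]-7-(prop-2-en-1-yloxy)-3,4-dihydro-2H-chromen-4-ol (mixture at C4 and cyclohexenone C1) | CC(C)=CCc1cc2c(cc1OCC=C)OC[C@@H](C1CCC(OCC=C)=CC1=O)C2O | intermediate
15 | 6-[(3R)-6-(3-methylbut-2-en-1-yl)-7-(prop-2-en-1-yloxy)-3,4-dihydro-2H-chromen-3-yl]-3-(prop-2-en-1-yloxy)cyclohex-2-en-1-one (epimers at cyclohexenone C6) | CC(C)=CCc1cc2c(cc1OCC=C)OC[C@@H](C1CCC(OCC=C)=CC1=O)C2 | intermediate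
16 | 6-(phenylselanyl) derivative of 15 (chroman C3 unchanged in space; its CIP label becomes S) (not isolated) | CC(C)=CCc1cc2c(cc1OCC=C)OC[C@@H](C1([Se]c3ccccc3)CCC(OCC=C)=CC1=O)C2 | intermediate
17 | Se-oxide of 16 (not isolated) | CC(C)=CCc1cc2c(cc1OCC=C)OC[C@@H](C1([Se](=O)c3ccccc3)CCC(OCC=C)=CC1=O)C2 | intermediate
18 | 6-[(3R)-6-(3-methylbut-2-en-1-yl)-7-(prop-2-en-1-yloxy)-3,4-dihydro-2H-chromen-3-yl]-3-(prop-2-en-1-yloxy)cyclohexa-2,5-dien-1-one (not isolated) | CC(C)=CCc1cc2c(cc1OCC=C)OC[C@@H](C1=CCC(OCC=C)=CC1=O)C2 | intermediate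
19 | 2-[(3R)-6-(3-methylbut-2-en-1-yl)-7-(prop-2-en-1-yloxy)-3,4-dihydro-2H-chromen-3-yl]-5-(prop-2-en-1-yloxy)phenol | CC(C)=CCc1cc2c(cc1OCC=C)OC[C@@H](c1ccc(OCC=C)cc1O)C2 | intermediate
20 | 3-methylbut-2-enal | CC(C)=CC=O | starting material
21 | 4-(2-methylprop-1-en-1-yl)-8-[(3R)-6-(3-methylbut-2-en-1-yl)-7-(prop-2-en-1-yloxy)-3,4-dihydro-2H-chromen-3-yl]-2-phenyl-5-(prop-2-en-1-yloxy)-4H-1,3,2-benzodioxaborinine (not isolated) | CC(C)=CCc1cc2c(cc1OCC=C)OC[C@@H](c1ccc(OCC=C)c3c1OB(c4ccccc4)OC3C=C(C)C)C2 | intermediate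
22 | 2-[(3R)-6-(3-methylbut-2-en-1-yl)-7-(prop-2-en-1-yloxy)-3,4-dihydro-2H-chromen-3-yl]-6-(3-methylbut-2-en-1-ylidene)-5-(prop-2-en-1-yloxy)cyclohexa-2,4-dien-1-one (not isolated) | CC(C)=CCc1cc2c(cc1OCC=C)OC[C@@H](C1=CC=C(OCC=C)C(=CC=C(C)C)C1=O)C2 | intermediate
23 | (3R)-3-[2,2-dimethyl-5-(prop-2-en-1-yloxy)-2H-chromen-8-yl]-6-(3-methylbut-2-en-1-yl)-7-(prop-2-en-1-yloxy)-3,4-dihydro-2H-chromene | CC(C)=CCc1cc2c(cc1OCC=C)OC[C@@H](c1ccc(OCC=C)c3c1OC(C)(C)C=C3)C2 | intermediate
24 | (3R)-3-(5-hydroxy-2,2-dimethyl-2H-chromen-8-yl)-6-(3-methylbut-2-en-1-yl)-3,4-dihydro-2H-chromen-7-ol | CC(C)=CCc1cc2c(cc1O)OC[C@@H](c1ccc(O)c3c1OC(C)(C)C=C3)C2 | target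

**Summary**

Total step count: 13. Longest linear sequence: 11 steps (steps 1–4 and 7–13); the ring A branch (steps 5 and 6) has 2 steps.

Steps most likely to fail:

Step 8. The acyl-anion addition to the α-substituted, electron-rich acceptor may be slow or poorly face-selective, and the base may partly epimerise C3. Fallback: from 12 the cyclisation is run with an achiral, less hindered carbene (3-benzyl-5-(2-hydroxyethyl)-4-methylthiazolium chloride, Et3N, EtOH, 70 °C) to give the racemic chroman-4-one F1. The stereocenter is then set by Noyori asymmetric hydrogenation under dynamic kinetic resolution (RuCl2[(S)-xylbinap][(S)-daipen] or its antipode, KOt-Bu, H2, i-PrOH): the base equilibrates C3, and the catalyst reduces one ketone enantiomer and leaves the olefins alone. This should give the cis-(3R,4R)-chroman-4-ol F2, a single stereoisomer of 14, which is taken through step 10 and comes back to the route at 15.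

Step 11. Electrophilic selenium or the peracid may attack the prenyl and allyl olefins, and part of the selenoxide may eliminate toward the C3–H; the achiral exocyclic enone formed that way should lower the yield but not the enantiopurity of 19, since it does not aromatise under these conditions. Fallback: Saegusa–Ito dehydrogenation; from 15, LiN(i-Pr)2 and Me3SiCl (THF, −78 °C) give the trimethylsilyl dienol ether F4, and Pd(OAc)2 (1.05 equiv, MeCN, rt) effects β-hydride elimination into the ring to dienone 18, which tautomerises and comes back to the route at 19.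

Step 10. The C4 cation may lose the C3 proton to a 2H-chromene that is then reduced without stereocontrol, and the acid may attack the prenyl olefin or hydrolyse the enol ether. Fallback: radical Barton–McCombie deoxygenation; from 14, 1,1'-thiocarbonyldiimidazole (DMAP cat., CH2Cl2, rt) gives the O-(chroman-4-yl) imidazole-1-carbothioate F3, and Bu3SnH with AIBN (toluene, 80 °C) reduces it through the benzylic C4 radical, coming back to the route at 15.

Further compounds
F1 | step 8 | racemic 6-(3-methylbut-2-en-1-yl)-3-[2-oxo-4-(prop-2-en-1-yloxy)cyclohex-3-en-1-yl]-7-(prop-2-en-1-yloxy)-2,3-dihydro-4H-chromen-4-one | CC(C)=CCc1cc2c(cc1OCC=C)OCC(C1CCC(OCC=C)=CC1=O)C2=O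
F2 | step 8 | (3R,4R)-6-(3-methylbut-2-en-1-yl)-3-[2-oxo-4-(prop-2-en-1-yloxy)cyclohex-3-en-1-yl]-7-(prop-2-en-1-yloxy)-3,4-dihydro-2H-chromen-4-ol (cis) | CC(C)=CCc1cc2c(cc1OCC=C)OC[C@@H](C1CCC(OCC=C)=CC1=O)[C@H]2O
F3 | step 10 | O-{(3R)-6-(3-methylbut-2-en-1-yl)-3-[2-oxo-4-(prop-2-en-1-yloxy)cyclohex-3-en-1-yl]-7-(prop-2-en-1-yloxy)-3,4-dihydro-2H-chromen-4-yl} 1H-imidazole-1-carbothioate | CC(C)=CCc1cc2c(cc1OCC=C)OC[C@@H](C1CCC(OCC=C)=CC1=O)C2OC(=S)n1ccnc1
F4 | step 11 | (3R)-6-(3-methylbut-2-en-1-yl)-7-(prop-2-en-1-yloxy)-3-[4-(prop-2-en-1-yloxy)-2-(trimethylsilyloxy)cyclohexa-1,3-dien-1-yl]-3,4-dihydro-2H-chromene | CC(C)=CCc1cc2c(cc1OCC=C)OC[C@@H](C1=C(O[Si](C)(C)C)C=C(OCC=C)CC1)C2
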